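(The numbers in the tables were computed for an exercise, noise included.)

If both mirror images react through the same steps, and one does so s times as fast as the other (s is the selectivity factor), I can read the flask on one clock. I call the burn of a substrate the natural logarithm of 0.5 over its remaining fraction of both substrates charged.

| setting | delta | epsilon | flask |
|---|---|---|---|
| left-handed substrate | 0.10 M | 0.10 M | 0.10 M |
| right-handed substrate | 0.10 M | 0.10 M | 0.10 M |
| coupling partner | 0.30 M | 0.30 M | 0.300 M |
| catalyst | 2.5 mM | 9.8 mM | 4.9 mM |
| remark | run made earlier | run made earlier |  |
| time |  |  | 80 min |

- delta (time / min: right-handed substrate / %, left-handed substrate / %, left-handed product / %): 6.00: 47.8, 0, 50.8; 15.0: 44.4, 0.5, 51.4; 30.0: 42.0, 0.5, 48.9; 50.0: 42.0, 0, 50.2; 60.0: 42.4, 1.1, 48.7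
- epsilon (time / min: right-handed substrate / %, left-handed substrate / %, left-handed product / %): 6.00: 36.7, 1.0, 49.5; 15.0: 32.6, 0.4, 49.2; 30.0: 28.4, 0, 49.5; 50.0: 26.8, 0, 50.2; 60.0: 28.2, 0.5, 48.3

(readings scatter by 1 percentage point)

* whether the excess of right-handed substrate over left-handed substrate among what is left of the two reaches 98 % by 80 min (yes / no)
* the highest excess of right-handed substrate over left-handed substrate among what is left of the two up to 80 min

- catalyst is single-handed; left-handed substrate and right-handed substrate are mirror images of each other, charged as a racemate, each of them at the stated concentration

The wanted excess requires the left-handed burn to lead the right-handed burn by 4.60. In delta at 6.00 min, the right-handed burn reads 0.0450. I take the left-handed reading as below 1 percentage point, so its burn is at least 3.91 and s reads at least about 86.9, with the scatter of its readings. The needed burn of the right-handed substrate, the lead divided by s minus one, is then 0.0535.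

The right-handed substrate in epsilon burns at 0.0515 min⁻¹ on average over the first interval. Scaling by catalyst, I expect 0.0258 min⁻¹ over the same interval in the flask, which reaches the needed burn in about 2.07 min. The right-handed rate in epsilon then reads 0.00919 min⁻¹ from 15.0 min to 30.0 min, and later readings stay level within scatter. The right-handed plateaus of delta and epsilon, scaled to the flask and averaged, give an end burn of 0.315, against 2.06 if the first rate were kept up. That is still 5.89 times the needed burn, so I expect yes.

The forecast also says yes, with a top of 99.9 %, holding that “selectivity is very high”; its floor for s, about 100, is higher than mine.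

    coupling partner + catalyst + left-handed substrate → catalyst + left-handed product (k = 46.7 L² mol⁻² s⁻¹)
    coupling partner + catalyst + right-handed substrate → catalyst + right-handed product (k = 0.497 L² mol⁻² s⁻¹)
    coupling partner → decomposed reagent (k = 0.00126 s⁻¹)
    coupling partner → decomposition product (k = 3.34 × 10⁻⁵ s⁻¹)

The flask gives yes, with a top of 100 %. The wanted excess arrives in the flask at 1.68 min, with 47.6 % right-handed substrate left, a right-handed burn of 0.0492. The flask's right-handed burn at 80.0 min is 0.324, more than the needed burn by a factor of 6.06. Delta, with half the flask's catalyst, has a right-handed plateau burn reading 0.171, which is 3.20 times the needed burn.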